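**Plan**

- The target is a 4H-pyran-4-one (O1, C2 propanoyl, C3–Br, C4=O, C5–Br, C6–Br) with no stereocentre. Working backwards, the side-chain C=O is traced to a 1-ethylvinyl group, then C6–Br, C5–Br and C3–Br are removed, then the two ring double bonds, which leaves 2-(but-1-en-2-yl)tetrahydropyran-4-one.
- In that ring C2 sits on O1 and C3 is alpha to the C4 ketone. The C2–C3 bond therefore joins an oxocarbenium carbon to an enolate carbon, the pair released when a 4-methylene-1,3-dioxane is ionised (Petasis–Ferrier rearrangement), and this bond is cut next.
- The enol acetal is cut at its exocyclic C=CH2 (lactone methylenation) and at the two acetal C–O bonds, which leads to 3-hydroxypropanoic acid and 2-ethylacrolein.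
- Forward: the two building blocks are joined as an acetal and methylenated, and the only ring closes in step 4. Dehydrogenation, C3/C5 bromination and C6 zincation–bromination follow. The alkene is cleaved to the ketone last, because an enolisable ketone would be deprotonated by the zinc amide.
- Stereochemistry: C2 of 4, 5 and 7 is racemic and is erased by the dehydrogenation in step 5.

Key step: step 4

Assumption: 3-hydroxypropanoic acid is sold as an aqueous solution and is freed of water by azeotropic evaporation with toluene below 35 °C directly before step 1; Cp2TiMe2, Me2AlCl, TMPZnCl·LiCl and IBX are used as purchased.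

**Route**

Step 1
Reactants: 1 3-hydroxypropanoic acid
Product: 2 trimethylsilyl 3-(trimethylsilyloxy)propanoate
Conditions: HMDS (1.5 equiv), Me3SiCl (cat.), CH2Cl2, rt; volatiles removed in vacuo
Reagents that add atoms: hexamethyldisilazane, C[Si](C)(C)N[Si](C)(C)C
Why: O-silylation of the alcohol and the acid by HMDS, driven by loss of NH3, should give the bis-silyl derivative that allows the acetal to be closed without protic acid or water.

Step 2
Reactants: 2 trimethylsilyl 3-(trimethylsilyloxy)propanoate; 3 2-ethylacrolein
Product: 4 2-(but-1-en-2-yl)-1,3-dioxan-4-one (racemic)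
Conditions: Me3SiOTf (10 mol%), CH2Cl2, −78 °C; Et3N quench
Reagents that add atoms: none
Why: Silyl-triflate-catalysed acetalisation of a silyl ether/silyl ester pair with an aldehyde, the standard aprotic entry to 1,3-dioxan-4-ones from bis-silylated beta-hydroxy acids, should close the ring with loss of (Me3Si)2O, the enal reacting at its carbonyl carbon at low temperature and the single centre C2 forming as a racemate.

Step 3
Reactants: 4 2-(but-1-en-2-yl)-1,3-dioxan-4-one (racemic)
Product: 5 2-(but-1-en-2-yl)-4-methylidene-1,3-dioxane (racemic)
Conditions: Cp2TiMe2 (2 equiv), THF, 65 °C, dark; filtration through basic alumina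
Reagents that add atoms: dimethyltitanocene Cp2TiMe2, C[Ti](C)(C1C=CC=C1)C1C=CC=C1
Why: Petasis methylenation, in which Cp2TiMe2 loses methane on heating to give Cp2Ti=CH2 that olefinates the lactone carbonyl through an oxatitanacyclobutane, should convert the dioxanone into the enol acetal without the Lewis acidity that would open the acetal.

Step 4
Reactants: 5 2-(but-1-en-2-yl)-4-methylidene-1,3-dioxane (racemic)
Product: 7 2-(but-1-en-2-yl)tetrahydro-4H-pyran-4-one (racemic), via ring-opened oxocarbenium enolate zwitterion 6 (not isolated)
Conditions: Me2AlCl (1.2 equiv), CH2Cl2, −78 → 0 °C; aq. NaHCO3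
Reagents that add atoms: none
Why: Me2AlCl should bind the enol-ether oxygen O3 of 5 and break the C2–O3 acetal bond, giving zwitterion 6, in which an O1=C2 oxocarbenium ion conjugated with the 1-ethylvinyl group is paired with the aluminium enolate of a methyl ketone. The enolate carbon (the former exocyclic methylene, future C3) then adds to the oxocarbenium carbon C2 in an aldol-type step, so the acetal oxygen O1 becomes the ring oxygen and the ring bond C2–C3 is made. The closest known reaction type is the Petasis–Ferrier rearrangement of 4-methylene-1,3-dioxanes to tetrahydropyran-4-ones under Me2AlCl. The one ring closes in a 6-(enolendo)-endo-trig mode. The only new stereocentre, C2, arises as a racemate because 5 is racemic and has no other centre, and it is removed in step 5, so no control is required. The step needs C- rather than O-recombination and attack at C2 rather than at the vinylogous methylene end of the alkoxyallyl cation: O-recombination only regenerates 5 and is reversible, attack at C2 is a six-membered chair-like closure inside the aluminium-bound ion pair whereas the vinylogous end would demand an eight-membered ring, and Me2AlCl has no beta-hydrogen with which to reduce the ketone.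

Step 5
Reactants: 7 2-(but-1-en-2-yl)tetrahydro-4H-pyran-4-one (racemic)
Product: 9 2-(but-1-en-2-yl)-4H-pyran-4-one, via 6-(but-1-en-2-yl)-2,3-dihydro-4H-pyran-4-one 8 (not isolated)
Conditions: IBX (3 equiv), DMSO–toluene, 75 °C
Reagents that add atoms: none
Why: IBX dehydrogenation of ketones (enol capture by the hypervalent iodine reagent, then loss of the beta-hydrogen) should act first toward C2, whose hydrogen is allylic and alpha to oxygen, and then toward C6, ending at the cross-conjugated pyranone and erasing the C2 stereocentre.

Step 6
Reactants: 9 2-(but-1-en-2-yl)-4H-pyran-4-one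
Product: 11 3,5-dibromo-2-(but-1-en-2-yl)-4H-pyran-4-one, via 5-bromo-2-(but-1-en-2-yl)-4H-pyran-4-one 10 (not isolated)
Conditions: NBS (2.1 equiv), DMF, 0 °C → rt, dark
Reagents that add atoms: N-bromosuccinimide, O=C1CCC(=O)N1Br
Why: Electrophilic substitution of a 4-pyranone by NBS should occur at C5 and then C3, the beta-carbons of its two vinylogous ester units that O1 activates, while the exocyclic alkene, cross-conjugated with O1 and electron-poor, should react more slowly under ionic conditions in the dark.

Step 7
Reactants: 11 3,5-dibromo-2-(but-1-en-2-yl)-4H-pyran-4-one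
Product: 13 3,5,6-tribromo-2-(but-1-en-2-yl)-4H-pyran-4-one, via C6-pyranylzinc chloride 12 (not isolated)
Conditions: TMPZnCl·LiCl (1.2 equiv), THF, 0 °C → rt; then NBS (1.3 equiv), −30 °C → rt; aq. NH4Cl
Reagents that add atoms: N-bromosuccinimide, O=C1CCC(=O)N1Br
Why: Directed zincation of 4-pyranones next to the ring oxygen by the hindered amide base TMPZnCl·LiCl should remove the only ring hydrogen, C6–H (acidified by O1, the C5 bromine and the vinylogous carbonyl), to give a covalent C–Zn species that neither opens the ring nor eliminates the neighbouring bromide, and bromine transfer from NBS to this carbon, chosen over Br2 to spare the side-chain alkene, should install the third bromine.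

Step 8
Reactants: 13 3,5,6-tribromo-2-(but-1-en-2-yl)-4H-pyran-4-one
Product: 15 3,5,6-tribromo-2-propanoyl-4H-pyran-4-one (target), via secondary ozonide 14 (not isolated)
Conditions: O3, CH2Cl2, −78 °C, stopped at first persistent blue, N2 purge; Me2S (1.5 equiv), −78 °C → rt
Reagents that add atoms: ozone, [O-][O+]=O
Why: Ozonolysis with reductive work-up should cleave only the exocyclic 1,1-disubstituted alkene, since electrophilic ozone adds far more slowly to the tetrasubstituted ring double bonds that carry bromine and the carbonyl, and Me2S should reduce the ozonide to the propanoyl ketone and formaldehyde under anhydrous, non-basic conditions that the C6 bromide tolerates.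

**Compound list**

1 | 3-hydroxypropanoic acid | OCCC(=O)O | starting material
2 | trimethylsilyl 3-(trimethylsilyloxy)propanoate | C[Si](C)(C)OCCC(=O)O[Si](C)(C)C | intermediate
3 | 2-ethylacrolein (2-methylidenebutanal) | CCC(=C)C=O | starting material
4 | 2-(but-1-en-2-yl)-1,3-dioxan-4-one (racemic) | C=C(CC)C1OCCC(=O)O1 | intermediate
5 | 2-(but-1-en-2-yl)-4-methylidene-1,3-dioxane (racemic) | C=C(CC)C1OCCC(=C)O1 | intermediate
6 | ring-opened zwitterion: (E/Z)-O-alkylidene oxocarbenium ion of 2-ethylacrolein tethered to the chlorodimethylaluminate enolate of a methyl ketone | C=C(CC[O+]=CC(=C)CC)O[Al-](C)(C)Cl | intermediate (not isolated)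
7 | 2-(but-1-en-2-yl)tetrahydro-4H-pyran-4-one (racemic) | C=C(CC)C1CC(=O)CCO1 | intermediate
8 | 6-(but-1-en-2-yl)-2,3-dihydro-4H-pyran-4-one | C=C(CC)C1=CC(=O)CCO1 | intermediate (not isolated)
9 | 2-(but-1-en-2-yl)-4H-pyran-4-one | C=C(CC)c1cc(=O)cco1 | intermediate
10 | 5-bromo-2-(but-1-en-2-yl)-4H-pyran-4-one | C=C(CC)c1cc(=O)c(Br)co1 | intermediate (not isolated)
11 | 3,5-dibromo-2-(but-1-en-2-yl)-4H-pyran-4-one | C=C(CC)c1occ(Br)c(=O)c1Br | intermediate
12 | [3,5-dibromo-2-(but-1-en-2-yl)-4-oxo-4H-pyran-6-yl]zinc chloride (LiCl-complexed) | C=C(CC)c1oc([Zn]Cl)c(Br)c(=O)c1Br | intermediate (not isolated)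
13 | 3,5,6-tribromo-2-(but-1-en-2-yl)-4H-pyran-4-one | C=C(CC)c1oc(Br)c(Br)c(=O)c1Br | intermediate
14 | 3-ethyl-3-(3,5,6-tribromo-4-oxo-4H-pyran-2-yl)-1,2,4-trioxolane (racemic) | CCC1(OCOO1)c1oc(Br)c(Br)c(=O)c1Br | intermediate (not isolated)
15 | 3,5,6-tribromo-2-propanoyl-4H-pyran-4-one (CNP0423242.0; also named 2,3,5-tribromo-6-propanoyl-4H-pyran-4-one) | CCC(=O)c1oc(Br)c(Br)c(=O)c1Br | target

**Step count**

Total steps: 8. Longest linear sequence: 8 steps (from 3-hydroxypropanoic acid 1).

**Steps most likely to fail**

Step 6. Bromine transfer to the side-chain alkene (addition or allylic substitution) may compete with ring substitution, or the second substitution at the hindered C3 may lag. The fallback sets out from 9 and lets the alkene react on purpose. Br2 (3.2 equiv) in CH2Cl2 at 0 °C followed by pyridine should add across both ring double bonds and the side-chain alkene. The ring adducts then lose HBr, because the alpha-bromo ether bromide is labile and the proton alpha to the carbonyl is acidic. This should give 3,5-dibromo-2-(1,2-dibromobutan-2-yl)-4H-pyran-4-one F1 (racemic), in which the alkene is stored as its vicinal dibromide. NaI in acetone at rt should then remove the two side-chain bromines by anti-elimination while leaving the vinylic ring bromides, which returns to the route at 11.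

Step 5. The oxidation may stall after the first dehydrogenation, since the vinylogous ester 8 enolises reluctantly, or the allylic CH2 of the ethyl group may be oxidised at the temperature required. The fallback sets out from 7 and replaces dehydrogenation by halogenation–elimination. Phenyltrimethylammonium tribromide (2 equiv, THF, 0 °C) brominates ketones through the enol in preference to adding to isolated alkenes. It should give 3,5-dibromo-2-(but-1-en-2-yl)tetrahydro-4H-pyran-4-one F2 as a mixture of diastereomers. Li2CO3 and LiBr in DMF at 110 °C should then eliminate two molecules of HBr (C2–H with C3–Br, C6–H with C5–Br), which returns to the route at 9.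

Step 8. Ozone may also attack the ring double bonds, or the peroxidic intermediates and the sulfide may degrade the C6 vinylogous acyl bromide. The fallback sets out from 13 and cleaves the alkene in two stages without ozone. Catalytic OsO4 with N-methylmorpholine N-oxide and citric acid in t-BuOH–H2O at 0 °C should dihydroxylate only the unhindered exocyclic alkene, since osmylation of the tetrasubstituted bromo-enone double bonds is far slower. This gives 3,5,6-tribromo-2-(1,2-dihydroxybutan-2-yl)-4H-pyran-4-one F3 (racemic). Pb(OAc)4 in CH2Cl2 at 0 °C should then cleave the glycol under anhydrous, non-nucleophilic conditions, which returns to the route at 15.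

**Further compounds**

F1 | step 6 | 3,5-dibromo-2-(1,2-dibromobutan-2-yl)-4H-pyran-4-one (racemic) | CCC(Br)(CBr)c1occ(Br)c(=O)c1Br
F2 | step 5 | 3,5-dibromo-2-(but-1-en-2-yl)tetrahydro-4H-pyran-4-one (diastereomer mixture, racemic) | C=C(CC)C1OCC(Br)C(=O)C1Br
F3 | step 8 | 3,5,6-tribromo-2-(1,2-dihydroxybutan-2-yl)-4H-pyran-4-one (racemic) | CCC(O)(CO)c1oc(Br)c(Br)c(=O)c1Br
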